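The amounts I follow are fractions of each species' own charge, and the left-handed substrate is the one I choose to follow through both earlier runs.

| setting | teal | green | flask |
|---|---|---|---|
| left-handed substrate | 0.019 M | 0.028 M | 0.038 M |
| right-handed substrate | 0.019 M | 0.028 M | 0.038 M |
| coupling partner | 2 equiv | 2 equiv | 2.00 equiv |
| free catalyst | 10 mol% | 10 mol% | 10 mol% |
| added ligand | 2.2 mM | 2.2 mM | 2.2 mM |
| remark | run made earlier | run made earlier |  |
| time |  |  | 20 min |

| run | time / min | left-handed product / % | left-handed substrate / % |
|---|---|---|---|
| teal | 2.00 | 15 | 35 |
| teal | 4.00 | 24 | 25 |
| teal | 6.00 | 30 | 20 |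
| teal | 12.0 | 35 | 14 |
| teal | 25.0 | 38 | 10 |
| green | 2.00 | 25 | 25 |
| green | 6.00 | 37 | 14 |
| green | 12.0 | 43 | 9 |
| green | 15.0 | 42 | 6 |
| green | 25.0 | 44 | 6 |

(scatter of a reading: 1.5 percentage points)

- free catalyst is single-handed; left-handed substrate and right-handed substrate are mirror images of each other, charged as a racemate, each of them at the stated concentration

- concentration of left-handed product at 20 min, in M
- concentration of left-handed substrate at 20 min, in M
- concentration of coupling partner at 20 min, in M

In teal and green, left-handed substrate and left-handed product together stay near the left-handed charge, so I track one number: the depth, minus the natural logarithm of the fraction of that charge left. For a pseudo-first-order loss on a catalyst that itself dies at first order, other concentrations held, the depth integrates to a ceiling times one minus the catalyst's decay factor, so it flattens as the catalyst goes. Green's left-handed substrate readings at 15.0 min and 25.0 min stand equal, and I take the last readings of each run as ceilings: teal 1.61, green 2.12.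

I reckon the flask in two ways. The early slopes, 0.178 min⁻¹ and 0.347 min⁻¹, differ by a factor of 1.95, near the squared charge ratio of 2.17. Carrying that square from green gives a depth of 3.91, leaving 2.00%. The line through the two ceilings against charge gives, at the flask's charge, a carried depth of 2.69, leaving 6.80%. The two part, and the slope way cheats: the ceilings themselves rose by a factor of 1.32, less than the square. I commit to the line, as a reading with its scatter. No earlier run read the coupling partner, so depth gives no number for it.

The forecast gives 0.034 M, 0.0038 M and 0.116 M, placing the flask “near the plateau”; its left-handed substrate means a depth of 2.30, shallower than mine.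

The flask gives 0.0355 M, 0.00242 M and 0.00340 M: 6.4% of the left-handed charge is left, a depth of 2.75, close to the carried 2.69.

    free catalyst + left-handed substrate ⇌ catalyst intermediate A (K = 130 M⁻¹, k = 530 M⁻¹ min⁻¹)
    free catalyst + right-handed substrate ⇌ catalyst intermediate B (K = 18.0 M⁻¹, k = 300 M⁻¹ min⁻¹)
    coupling partner + catalyst intermediate A → free catalyst + left-handed product (k = 330 M⁻¹ min⁻¹)
    coupling partner + catalyst intermediate B → free catalyst + right-handed product (k = 150 M⁻¹ min⁻¹)
    2 coupling partner → self-condensation product (k = 1.90 M⁻¹ min⁻¹)
    free catalyst + added ligand ⇌ idle complex, settled at all times (K = 880 M⁻¹)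
    free catalyst → spent catalyst (k = 0.310 min⁻¹)

In the flask the left-handed side is nearly at rest. At 200 min the depth is 2.90, left-handed product stands at 0.0359 M, and coupling partner has gone from 4.5% to 1.22% of its charge; spent catalyst already stands at 85.9% of the catalyst charged at the asked time. For a neighbour flask charged with 40 mol% of free catalyst I scale the ceiling by 4.00, so the carried depth gives 10.8 there. That neighbour reaches 8.59, shallower than reckoned, with hardly any of the left-handed charge left and 0.0380 M of left-handed product.

The runs stem from a simulated flask on assumed constants, noise included.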